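The constant of the first exchange can be read from the earliest readings, while incoming ligand stands near its charge and the decay of starting complex is pseudo-first-order. The logarithm of the fraction left, taken over ligand concentration and time, gives 1.50 M⁻¹ s⁻¹ in Thursday's run and 1.43 M⁻¹ s⁻¹ in Sunday's, with a mean of 1.46 M⁻¹ s⁻¹. The decision is how much scavenger to charge to the next flask. Scavenger takes up leaving ligand, which may otherwise park starting complex as idle adduct.

| flask | starting complex | incoming ligand | scavenger | remark | time |
|---|---|---|---|---|---|
| Thursday's | 3 mM | 3 equiv | 1 equiv | run made earlier |  |
| Sunday's | 4 mM | 3 equiv | 1 equiv | run made earlier |  |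
| larch | 2.0 mM | 3.00 equiv | 1.50 equiv |  | 6.0 min |
| ash | 2.0 mM | 3.00 equiv | 1.00 equiv |  | 6.0 min |
| cedar | 2.0 mM | 3.00 equiv | 2.20 equiv |  | 6.0 min |

| run | time / s | starting complex / % | complex with one exchanged / % |
|---|---|---|---|
| Thursday's | 10.0 | 87.4 | 8.8 |
| Thursday's | 20.0 | 77.9 | 11.4 |
| Thursday's | 40.0 | 62.6 | 12.8 |
| Thursday's | 60.0 | 52.5 | 10.9 |
| Thursday's | 120 | 32.3 | 8.2 |
| Sunday's | 12.0 | 81.4 | 10.3 |
| Sunday's | 30.0 | 62.5 | 11.2 |
| Sunday's | 60.0 | 43.7 | 10.1 |
| Sunday's | 90.0 | 31.8 | 7.6 |
| Sunday's | 120 | 24.4 | 6.4 |

(each reading ± 0.5 percentage points)

- for leaving ligand the idle adduct is counted in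
- the numbers in the tables scatter by 0.5 percentage points (one standard deviation)
- what may be going on: starting complex + incoming ligand -> leaving ligand + complex with one exchanged; complex with one exchanged + incoming ligand -> leaving ligand + complex with two exchanged; leaving ligand + starting complex <-> idle adduct; scavenger + leaving ligand -> scavenged by-product; complex with one exchanged + incoming ligand -> over-reaction product

- part of the starting complex that has reacted at the end, larch
- part of the starting complex that has reacted at the end, ash
- part of the starting complex that has reacted at the end, cedar
- what raising the equivalents of scavenger from its lowest to its highest value here does to the part of the starting complex that has reacted (changes below 5 percentage points count as none) (no change / it falls / it rises)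

The reckoning works with the fraction left. Complex with one exchanged reads 12.8% at 40.0 s in Thursday's run, less than the 37.4% of starting complex lost by then. Both its onward steps take another incoming ligand, so as a rough rule each starting complex lost costs two. At 3.00 equiv of ligand, the ligand left in equivalents is 1 + 2 × left, and the rate law integrates to left / (1 + 2 × left) = exp(−reduced time) / 3. The reduced time is the constant times the starting complex charged times the time.

Sunday's last reading has a reduced time of 0.702. The rule leaves 24.7% there and 24.4% was read, so at 1 equiv of scavenger no slowing shows beyond the scatter. The planned flasks have a reduced time of 1.05, which lies past the end of both runs. The rule leaves 15.2%, so 84.8% has reacted, and it holds no term for scavenger. On Sunday's reading, my reckoning charges 1.00 equiv, as in ash, and expects no change with more.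

The forecast gives 86% for larch, 84.5% for ash and 86.5% for cedar, with no change, holding that “inhibition by adduct formation is weak”.

The flasks give 84.7% for larch, 85.5% for ash and 84.8% for cedar, which is no change: −0.74 percentage points from the lowest scavenger to the highest.

    starting complex + incoming ligand → leaving ligand + complex with one exchanged (k = 1.40 M⁻¹ s⁻¹)
    complex with one exchanged + incoming ligand → leaving ligand + complex with two exchanged (k = 2.68 M⁻¹ s⁻¹)
    leaving ligand + starting complex ⇌ idle adduct, settled at all times (K = 380 M⁻¹)
    scavenger + leaving ligand → scavenged by-product (k = 282 M⁻¹ s⁻¹)
    complex with one exchanged + incoming ligand → over-reaction product (k = 4.68 M⁻¹ s⁻¹)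

In cedar at 6.00 min, complex with one exchanged is made at 0.811 of the rate at which it is used up, and it holds 3.58% of the complex charged, while starting complex stands at 15% against the 15.2% reckoned from a reduced time of 1.05. Cedar's neighbour with 0.80 mM of starting complex, at the same equivalents and time, has a reduced time of 0.421, for which the rule leaves 38.9%, and that flask holds 38.8%.

Readings and results come from a simulation with constants of no real substance; the scatter is artificial.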